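The cyclopentane is disconnected at C1–C5. C1 is a benzylic quaternary carbon holding the aryl ring, a methyl group and the ring bonds to C2 and C5. It is therefore traced back to a tertiary benzylic cation whose methyl was a vinyl CH2. Enantioselective protonation of the 1-(1-arylvinyl)cyclobutanol 6 makes a cyclobutane carbon shift to C1. This single event forms C1–C5, enlarges the four-membered ring to the cyclopentanone and fixes the quaternary stereocentre. The C2 ketone of 7 then activates C3 for methylenation and is replaced by the C2 methyl. Palladium-bound hydride sets C2, and borylation with invertive bromination delivers the (Z)-bromomethylidene.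

Key step: step 4

Numbering used below: C1 is the quaternary carbon, C2 is CH(CH3), C3 is the alkylidene carbon, and C4 and C5 are the ring CH2 groups. Aryl positions are primed: C1' is the attachment point, C2' carries oxygen, C4' carries methyl, C5' carries bromine.

Assumption: the sense of induction of the confined acid cannot be predicted. The catalyst antipode that gives (S)-7 is fixed in a trial run, and both antipodes are accessible from (R)- or (S)-BINOL.

Step 1
Reactants: 1 1-(2-hydroxy-4-methylphenyl)ethan-1-one
Product: 2 1-(2-methoxy-4-methylphenyl)ethan-1-one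
Conditions: MeI, K2CO3, acetone, reflux
Reagents that add atoms: iodomethane, CI
Why: Williamson O-methylation of the phenoxide; the methyl ether is small, inert to n-BuLi and to strong acid, and keeps the ring a good donor for the later cation.

Step 2
Reactants: 2 1-(2-methoxy-4-methylphenyl)ethan-1-one
Product: 3 N'-[(1E)-1-(2-methoxy-4-methylphenyl)ethylidene]-2,4,6-tri(propan-2-yl)benzene-1-sulfonohydrazide
Conditions: 2,4,6-triisopropylbenzenesulfonohydrazide, cat. HCl, MeOH, rt
Reagents that add atoms: 2,4,6-triisopropylbenzenesulfonohydrazide, CC(C)c1cc(C(C)C)c(S(=O)(=O)NN)c(C(C)C)c1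
Why: Acid-catalysed hydrazone condensation; the isopropyl groups block ortho-lithiation of the sulfonyl arene in the next step, so two equivalents of base suffice.

Step 3
Reactants: 3 N'-[(1E)-1-(2-methoxy-4-methylphenyl)ethylidene]-2,4,6-tri(propan-2-yl)benzene-1-sulfonohydrazide; 4 cyclobutanone
Product: 6 1-[1-(2-methoxy-4-methylphenyl)ethenyl]cyclobutan-1-ol, via 1-arylvinyllithium 5 (not isolated)
Conditions: n-BuLi (2.1 equiv), THF, −78 → 0 °C; then 4, −78 °C → rt; then H2O
Reagents that add atoms: none
Why: Shapiro reaction: double deprotonation, then loss of sulfinate and N2, gives the α-arylvinyllithium, which adds 1,2 to cyclobutanone because rehybridisation of the strained carbonyl favours addition over enolisation.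

Step 4
Reactants: 6 1-[1-(2-methoxy-4-methylphenyl)ethenyl]cyclobutan-1-ol
Product: 7 (2S)-2-(2-methoxy-4-methylphenyl)-2-methylcyclopentan-1-one
Conditions: BINOL-derived imidodiphosphorimidate (IDPi, N-triflyl core, bulky 3,3'-aryl groups; 5 mol %), dry toluene, −40 °C
Reagents that add atoms: none
Why: The confined chiral acid protonates the terminal CH2 of the electron-rich styrene, which becomes the C1 methyl, and leaves a tertiary benzylic cation at C1 (stabilised by the ortho methoxy and para methyl groups) paired with the chiral imidodiphosphorimidate anion, itself hydrogen-bonded to the carbinol OH. One of the two equivalent cyclobutane CH2 carbons (the future C5) then shifts from the carbinol carbon to C1 while the carbinol carbon becomes the C2 carbonyl and hands the proton back to the catalyst, the loss of four-ring strain making the shift fast and irreversible. The closest known reaction type is the catalytic enantioselective protonation-initiated semipinacol ring expansion of aryl- or oxygen-substituted vinyl cycloalkanols under chiral strong-acid or HCl/chiral hydrogen-bond-donor catalysis. The cyclopentane ring is closed by a four-to-five ring enlargement through a suprafacial 1,2-alkyl shift, not by an endo or exo cyclisation. The single new stereocentre C1 is under catalyst control: the anion covers one face of the planar cation, so C5 bonds to the open face and gives (S)-7. The step needs alkene protonation to win over ionisation of the tertiary alcohol, which the substrate secures because the aryl group sits on the central carbon of the alternative allyl cation and cannot stabilise it; the O-methyl group blocks escape to a neutral ortho-quinone methide, and 7 has no hydrogen at C1 through which it could racemise.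

Step 5
Reactants: 7 (2S)-2-(2-methoxy-4-methylphenyl)-2-methylcyclopentan-1-one
Product: 10 (2S)-2-(2-methoxy-4-methylphenyl)-2-methyl-5-methylidenecyclopentan-1-one, via Mannich base 8 (not isolated), via methiodide 9 (not isolated)
Conditions: LiN(SiMe3)2, THF, −78 °C; Me2N=CH2+ I−, −78 °C → rt; MeI, rt; aq. NaHCO3/CH2Cl2
Reagents that add atoms: Eschenmoser's salt (N,N-dimethylmethyleneiminium iodide), C[N+](C)=C.[I-]; iodomethane, CI (retained only in intermediate 9)
Why: Mannich methylenation: C3 is the only enolisable position of 7, its lithium enolate is aminomethylated, and quaternisation followed by mild-base β-elimination of trimethylamine gives the exocyclic enone without touching C1.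

Step 6
Reactants: 10 (2S)-2-(2-methoxy-4-methylphenyl)-2-methyl-5-methylidenecyclopentan-1-one
Product: 12 methyl (1S,2S)-2-(2-methoxy-4-methylphenyl)-1,2-dimethyl-5-methylidenecyclopentyl carbonate, via lithium alkoxide 11 (not isolated)
Conditions: MeLi, Et2O, −78 °C; then ClCO2Me, −78 °C → rt
Reagents that add atoms: methyllithium, [Li]C; methyl chloroformate, COC(=O)Cl
Why: Hard MeLi adds 1,2 to the cross-conjugated enone (organolithium carbonyl addition) from the face opposite the aryl group and the tertiary lithium alkoxide is acylated in the same flask.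

Step 7
Reactants: 12 methyl (1S,2S)-2-(2-methoxy-4-methylphenyl)-1,2-dimethyl-5-methylidenecyclopentyl carbonate
Product: 13 1-[(1R,2S)-1,2-dimethyl-3-methylidenecyclopentyl]-2-methoxy-4-methylbenzene
Conditions: Pd2(dba)3·CHCl3 (2.5 mol %), n-Bu3P (10 mol %), HCO2H, Et3N, THF, rt → 45 °C
Reagents that add atoms: none
Why: Tsuji hydrogenolysis of an allylic carbonate: zerovalent palladium ionises 12 anti to the carbonate, that is on the ring face carrying the C1 methyl and remote from the aryl group; the formate ligand of the CH2-bound σ-allyl complex then loses CO2 and passes hydride to the more substituted terminus C2 on that same face, so hydrogen ends anti and the C2 methyl syn to the aryl group while the alkene stays exocyclic.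

Step 8
Reactants: 13 1-[(1R,2S)-1,2-dimethyl-3-methylidenecyclopentyl]-2-methoxy-4-methylbenzene
Product: 14 2-{(E)-[(2S,3R)-3-(2-methoxy-4-methylphenyl)-2,3-dimethylcyclopentylidene]methyl}-4,4,5,5-tetramethyl-1,3,2-dioxaborolane
Conditions: trans-RhCl(CO)(PPh3)2 (5 mol %), B2pin2, toluene/MeCN (3:1), 80 °C
Reagents that add atoms: bis(pinacolato)diboron, CC1(C)OB(OC1(C)C)B1OC(C)(C)C(C)(C)O1
Why: Rhodium-catalysed dehydrogenative borylation of a 1,1-disubstituted alkene: a rhodium boryl adds across C3=CH2 with boron on the terminal carbon and syn β-hydride elimination from the CH2B group restores the alkene, the rotamer that places the bulky boryl group on the C4 side, away from the C2 methyl, being preferred and giving the E geometry.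

Step 9
Reactants: 14 2-{(E)-[(2S,3R)-3-(2-methoxy-4-methylphenyl)-2,3-dimethylcyclopentylidene]methyl}-4,4,5,5-tetramethyl-1,3,2-dioxaborolane
Product: 16 1-[(1R,2R,3Z)-3-(bromomethylidene)-1,2-dimethylcyclopentyl]-2-methoxy-4-methylbenzene, via anti dibromide 15 (not isolated)
Conditions: Br2 (1.0 equiv), CH2Cl2, −78 °C, dark; then NaOMe, MeOH, −78 °C → rt
Reagents that add atoms: bromine, BrBr
Why: Bromodeboronation with inversion: anti addition of Br2 to the E-alkenylboronate gives 15, methoxide binds boron, and boron and the C3 bromide leave antiperiplanar so that the remaining bromine ends next to C2 (Z); at −78 °C the alkene should consume bromine before the anisole ring does, and any ring-brominated material converges on 17 in step 10.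

Step 10
Reactants: 16 1-[(1R,2R,3Z)-3-(bromomethylidene)-1,2-dimethylcyclopentyl]-2-methoxy-4-methylbenzene
Product: 17 1-bromo-5-[(1R,2R,3Z)-3-(bromomethylidene)-1,2-dimethylcyclopentyl]-4-methoxy-2-methylbenzene
Conditions: NBS, MeCN, 0 °C → rt, dark
Reagents that add atoms: N-bromosuccinimide, O=C1CCC(=O)N1Br
Why: Electrophilic aromatic bromination: the methoxy group directs para to C5', the only activated position not flanked by two substituents, while the bromoalkene is too electron-poor to compete and exclusion of light suppresses radical benzylic or allylic attack.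

Step 11
Reactants: 17 1-bromo-5-[(1R,2R,3Z)-3-(bromomethylidene)-1,2-dimethylcyclopentyl]-4-methoxy-2-methylbenzene
Product: 18 4-bromo-2-[(1R,2R,3Z)-3-(bromomethylidene)-1,2-dimethylcyclopentyl]-5-methylphenol
Conditions: BBr3, CH2Cl2, −78 → 0 °C; then cold aq. NaHCO3
Reagents that add atoms: none
Why: Lewis-acid aryl methyl ether cleavage: BBr3 binds the methoxy oxygen and bromide removes the methyl group by SN2; aryl and alkenyl bromides are inert to this, the electron-poor bromoalkene resists protonation, and the buffered quench keeps the free phenol from adding to C3.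

Compound list
1 | 1-(2-hydroxy-4-methylphenyl)ethan-1-one | CC(=O)c1ccc(C)cc1O | starting material
2 | 1-(2-methoxy-4-methylphenyl)ethan-1-one | COc1cc(C)ccc1C(C)=O | intermediate
3 | N'-[(1E)-1-(2-methoxy-4-methylphenyl)ethylidene]-2,4,6-tri(propan-2-yl)benzene-1-sulfonohydrazide | COc1cc(C)ccc1/C(C)=N/NS(=O)(=O)c1c(C(C)C)cc(C(C)C)cc1C(C)C | intermediate
4 | cyclobutanone | O=C1CCC1 | starting material
5 | [1-(2-methoxy-4-methylphenyl)ethenyl]lithium | [Li]C(=C)c1ccc(C)cc1OC | intermediate
6 | 1-[1-(2-methoxy-4-methylphenyl)ethenyl]cyclobutan-1-ol | COc1cc(C)ccc1C(=C)C1(O)CCC1 | intermediate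
7 | (2S)-2-(2-methoxy-4-methylphenyl)-2-methylcyclopentan-1-one | COc1cc(C)ccc1[C@]2(C)CCCC2=O | intermediate
8 | (2S)-5-[(dimethylamino)methyl]-2-(2-methoxy-4-methylphenyl)-2-methylcyclopentan-1-one (both C5 epimers) | COc1cc(C)ccc1[C@]2(C)CCC(CN(C)C)C2=O | intermediate
9 | {[(3S)-3-(2-methoxy-4-methylphenyl)-3-methyl-2-oxocyclopentyl]methyl}trimethylazanium iodide (both epimers at the CH carbon) | COc1cc(C)ccc1[C@]2(C)CCC(C[N+](C)(C)C)C2=O.[I-] | intermediate
10 | (2S)-2-(2-methoxy-4-methylphenyl)-2-methyl-5-methylidenecyclopentan-1-one | COc1cc(C)ccc1[C@]2(C)CCC(=C)C2=O | intermediate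
11 | lithium (1S,2S)-2-(2-methoxy-4-methylphenyl)-1,2-dimethyl-5-methylidenecyclopentan-1-olate (oxygen syn to aryl) | COc1cc(C)ccc1[C@]2(C)CCC(=C)[C@]2(C)[O-].[Li+] | intermediate
12 | methyl (1S,2S)-2-(2-methoxy-4-methylphenyl)-1,2-dimethyl-5-methylidenecyclopentyl carbonate | COc1cc(C)ccc1[C@]2(C)CCC(=C)[C@]2(C)OC(=O)OC | intermediate
13 | 1-[(1R,2S)-1,2-dimethyl-3-methylidenecyclopentyl]-2-methoxy-4-methylbenzene (C2 methyl syn to aryl) | COc1cc(C)ccc1[C@]2(C)CCC(=C)[C@@H]2C | intermediate
14 | 2-{(E)-[(2S,3R)-3-(2-methoxy-4-methylphenyl)-2,3-dimethylcyclopentylidene]methyl}-4,4,5,5-tetramethyl-1,3,2-dioxaborolane (boron on the C4 side) | COc1cc(C)ccc1[C@]2(C)CC/C(=C\B3OC(C)(C)C(C)(C)O3)[C@@H]2C | intermediate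
15 | 2-{(S)-bromo[(1R,2R,3R)-1-bromo-3-(2-methoxy-4-methylphenyl)-2,3-dimethylcyclopentyl]methyl}-4,4,5,5-tetramethyl-1,3,2-dioxaborolane (anti adduct, drawn with the ring C–Br trans to the C2 methyl; the other anti adduct collapses to the same alkene) | COc1cc(C)ccc1[C@]2(C)CC[C@](Br)([C@@H](Br)B3OC(C)(C)C(C)(C)O3)[C@@H]2C | intermediate
16 | 1-[(1R,2R,3Z)-3-(bromomethylidene)-1,2-dimethylcyclopentyl]-2-methoxy-4-methylbenzene | COc1cc(C)ccc1[C@]2(C)CC/C(=C/Br)[C@@H]2C | intermediate
17 | 1-bromo-5-[(1R,2R,3Z)-3-(bromomethylidene)-1,2-dimethylcyclopentyl]-4-methoxy-2-methylbenzene | COc1cc(C)c(Br)cc1[C@]2(C)CC/C(=C/Br)[C@@H]2C | intermediate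
18 | 4-bromo-2-[(1R,2R,3Z)-3-(bromomethylidene)-1,2-dimethylcyclopentyl]-5-methylphenol | Cc1cc(O)c([C@]2(C)CC/C(=C/Br)[C@@H]2C)cc1Br | target

Total step count: 11. Longest linear sequence: 11 steps (1 → 18); cyclobutanone 4 enters in step 3.

Steps most likely to fail

Step 4. The ion pair may be too loose for good facial discrimination, because the ortho substituent twists the aryl ring and lengthens the life of the cation. Acid-induced oligomerisation of the styrene may also consume material. The fallback sets out from 6 and replaces the proton by a sulfenium group. An enantioselective sulfenylative semipinacol rearrangement is run with N-(phenylsulfanyl)succinimide, a chiral BINAM-derived selenophosphoramide Lewis base and a sulfonic acid co-catalyst in CH2Cl2 at low temperature. It passes through a configurationally stable thiiranium ion that the migrating ring carbon opens from the rear. It should give (2R)-2-(2-methoxy-4-methylphenyl)-2-[(phenylsulfanyl)methyl]cyclopentan-1-one F1. Hydrogenolysis of the C–S bond with acetone-deactivated Raney Ni in EtOH turns CH2SPh into the C1 methyl and rejoins the route at 7.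

Step 8. Three things may go wrong:
- Rhodium hydride formed during the reaction may move the exocyclic alkene into the ring and erase C2.
- β-Hydride elimination may run towards C2 or C4 and give allylboronates.
- The hindered alkene may react slowly or with weak E/Z discrimination.

The fallback sets out from 13. Lemieux–Johnson cleavage (K2OsO4·2H2O cat., NaIO4, 2,6-lutidine, dioxane/H2O) removes the methylene carbon under near-neutral conditions that spare the epimerisable C2. It should give (2R,3R)-3-(2-methoxy-4-methylphenyl)-2,3-dimethylcyclopentan-1-one F2. Ramirez olefination (CBr4, PPh3, toluene, 60–80 °C) gives 1-[(1R,2R)-3-(dibromomethylidene)-1,2-dimethylcyclopentyl]-2-methoxy-4-methylbenzene F3. Hydrogenolysis with Bu3SnH catalysed by Pd(PPh3)4 follows. Zerovalent palladium inserts into the less hindered C–Br bond on the C4 side, so the bromine next to C2 remains. The fallback rejoins the route at 16 and bypasses 14 and 15.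

Step 7. Hydride may be delivered to the CH2 terminus and give the tetrasubstituted ring alkene. The allylpalladium species may lose a β-hydrogen to give dienes. Facial exchange of palladium may erode the C2 configuration. The fallback sets out from 10 and uses a strictly regiospecific sigmatropic hydrogen transfer.
- MeLi addition with an aqueous quench gives (1S,2S)-2-(2-methoxy-4-methylphenyl)-1,2-dimethyl-5-methylidenecyclopentan-1-ol F4.
- Babler–Dauben oxidative transposition with pyridinium chlorochromate, [C5H5NH][CrO3Cl], in CH2Cl2 gives (3R)-3-(2-methoxy-4-methylphenyl)-2,3-dimethylcyclopent-1-ene-1-carbaldehyde F5.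
- Condensation with 4-methylbenzenesulfonohydrazide in EtOH gives N'-{(E)-[(3R)-3-(2-methoxy-4-methylphenyl)-2,3-dimethylcyclopent-1-en-1-yl]methylidene}-4-methylbenzene-1-sulfonohydrazide F6.
- Reduction with catecholborane (CHCl3, 0 °C) and then NaOAc·3H2O at reflux expels sulfinate to give {[(3R)-3-(2-methoxy-4-methylphenyl)-2,3-dimethylcyclopent-1-en-1-yl]methyl}diazene F7.
- The retro-ene loss of N2 from F7 places hydrogen on C2 from the face anti to the aryl group and rejoins the route at 13.

Further compounds
F1 | step 4 | (2R)-2-(2-methoxy-4-methylphenyl)-2-[(phenylsulfanyl)methyl]cyclopentan-1-one | COc1cc(C)ccc1[C@]2(CSc3ccccc3)CCCC2=O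
F2 | step 8 | (2R,3R)-3-(2-methoxy-4-methylphenyl)-2,3-dimethylcyclopentan-1-one | COc1cc(C)ccc1[C@]2(C)CCC(=O)[C@@H]2C
F3 | step 8 | 1-[(1R,2R)-3-(dibromomethylidene)-1,2-dimethylcyclopentyl]-2-methoxy-4-methylbenzene | COc1cc(C)ccc1[C@]2(C)CCC(=C(Br)Br)[C@@H]2C
F4 | step 7 | (1S,2S)-2-(2-methoxy-4-methylphenyl)-1,2-dimethyl-5-methylidenecyclopentan-1-ol | COc1cc(C)ccc1[C@]2(C)CCC(=C)[C@]2(C)O
F5 | step 7 | (3R)-3-(2-methoxy-4-methylphenyl)-2,3-dimethylcyclopent-1-ene-1-carbaldehyde | COc1cc(C)ccc1[C@]2(C)CCC(C=O)=C2C
F6 | step 7 | N'-{(E)-[(3R)-3-(2-methoxy-4-methylphenyl)-2,3-dimethylcyclopent-1-en-1-yl]methylidene}-4-methylbenzene-1-sulfonohydrazide | COc1cc(C)ccc1[C@]2(C)CCC(/C=N/NS(=O)(=O)c3ccc(C)cc3)=C2C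
F7 | step 7 | {[(3R)-3-(2-methoxy-4-methylphenyl)-2,3-dimethylcyclopent-1-en-1-yl]methyl}diazene | COc1cc(C)ccc1[C@]2(C)CCC(CN=N)=C2C
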